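The route rests on cutting the C3–C1′ bond between the pyranone ring and the dienyl chain. C3 is an enol-lactone carbon, so O2–C3=C4 is read as a latent aryl alkyne. The key step is a Sonogashira coupling of an ethynyl benzodioxinone (C1 carboxyl and C8 hydroxyl tied in one acetonide, chlorine and free C6 phenol in place) with the unprotected (E,E)-dienyl iodide carrying the complete tetrahydrofuran ring. It joins both halves without protecting groups and with retention of alkene geometry. A gold-catalysed 6-endo closure then forms the pyranone ring and frees the C8 hydroxyl. The tetrahydrofuran stereocentres derive from (R)-pent-4-en-2-ol, one catalytic epoxidation and a stereospecific 5-endo epoxide opening.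

Key step: step 10

Remark: locants C1–C8a refer to the isochromenone ring and C2–C5 to the tetrahydrofuran ring of the target; for compounds 1–7 the locants of the benzodioxinone ring are used.

Step 1
Reactants: 1 5,7-dihydroxy-2,2-dimethyl-4H-1,3-benzodioxin-4-one
Product: 2 5-hydroxy-2,2-dimethyl-7-[(triisopropylsilyl)oxy]-4H-1,3-benzodioxin-4-one
Conditions: TIPSCl (1.05 equiv), imidazole, CH2Cl2, 0 °C
Reagents that add atoms: chlorotriisopropylsilane, CC(C)[Si](Cl)(C(C)C)C(C)C
Why: Selective O-silylation, because the C5 hydroxyl is locked in a hydrogen bond to the C4 carbonyl and only the more acidic, accessible C7 phenol should react.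

Step 2
Reactants: 2 5-hydroxy-2,2-dimethyl-7-[(triisopropylsilyl)oxy]-4H-1,3-benzodioxin-4-one
Product: 3 2,2-dimethyl-4-oxo-7-[(triisopropylsilyl)oxy]-4H-1,3-benzodioxin-5-yl trifluoromethanesulfonate
Conditions: Tf2O, pyridine, CH2Cl2, 0 °C
Reagents that add atoms: trifluoromethanesulfonic anhydride, O=S(=O)(OS(=O)(=O)C(F)(F)F)C(F)(F)F
Why: O-Triflation of the remaining chelated phenol turns C5 into a cross-coupling site activated by the ortho carbonyl.

Step 3
Reactants: 3 2,2-dimethyl-4-oxo-7-[(triisopropylsilyl)oxy]-4H-1,3-benzodioxin-5-yl trifluoromethanesulfonate; 4 trimethylsilylacetylene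
Product: 5 2,2-dimethyl-7-[(triisopropylsilyl)oxy]-5-[(trimethylsilyl)ethynyl]-4H-1,3-benzodioxin-4-one
Conditions: Pd(PPh3)2Cl2 (5 mol %), CuI (10 mol %), Et3N, DMF, 60 °C
Reagents that add atoms: none
Why: Sonogashira coupling of the electron-poor aryl triflate with the terminal alkyne installs the two carbons that become C3 and C4 of the pyranone ring.

Step 4
Reactants: 5 2,2-dimethyl-7-[(triisopropylsilyl)oxy]-5-[(trimethylsilyl)ethynyl]-4H-1,3-benzodioxin-4-one
Product: 6 5-ethynyl-7-hydroxy-2,2-dimethyl-4H-1,3-benzodioxin-4-one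
Conditions: Bu4NF (2.2 equiv), AcOH (2.2 equiv), THF, 0 °C
Reagents that add atoms: none
Why: Fluoride-mediated desilylation cleaves the alkynyl carbon–silicon bond and the aryl silyl ether in one operation, while acetic acid buffering protects the base-sensitive acyl acetal.

Step 5
Reactants: 6 5-ethynyl-7-hydroxy-2,2-dimethyl-4H-1,3-benzodioxin-4-one
Product: 7 6-chloro-5-ethynyl-7-hydroxy-2,2-dimethyl-4H-1,3-benzodioxin-4-one
Conditions: SO2Cl2 (1.0 equiv), Et2O, 0 °C
Reagents that add atoms: sulfuryl chloride, O=S(=O)(Cl)Cl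
Why: Electrophilic aromatic chlorination, in which the free C7 phenol activates C6 and C8, and attack at C6 (also para to the ring oxygen O1, the site next to the carbon substituent that is chlorinated in orsellinate-type resorcylates) is expected to prevail over attack at C8 between two oxygens.

Step 6
Reactants: 8 (R)-pent-4-en-2-ol; 9 (E)-but-2-enal
Product: 10 (R,E)-5-hydroxyhex-2-enal
Conditions: second-generation Grubbs catalyst (3 mol %), 9 (5 equiv), CH2Cl2, 40 °C
Reagents that add atoms: none
Why: Olefin cross-metathesis between the terminal alkene and the enal partner used in excess should give the conjugated E enal with loss of propene, the carbinol stereocentre not being involved.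

Step 7
Reactants: 10 (R,E)-5-hydroxyhex-2-enal
Product: 12 (E)-3-[(2R,3R)-3-[(2R)-2-hydroxypropyl]oxiran-2-yl]prop-2-enal, via epoxy aldehyde 11 (not isolated)
Conditions: (S)-2-[bis(3,5-bis(trifluoromethyl)phenyl)(trimethylsilyloxy)methyl]pyrrolidine (10 mol %), 35% aq. H2O2 (1.05 equiv), CH2Cl2, rt; then Ph3P=CHCHO (1.3 equiv), rt
Reagents that add atoms: hydrogen peroxide, OO; (triphenylphosphoranylidene)acetaldehyde, O=CC=P(c1ccccc1)(c1ccccc1)c1ccccc1
Why: Iminium-catalysed Weitz–Scheffer epoxidation (Jørgensen epoxidation) followed by a Wittig reaction in the same flask, in which the diaryl(silyloxy)methyl group of the (S)-catalyst shields one face of the E,s-trans iminium ion of 10, hydrogen peroxide adds to C3 from the open face and the resulting enamine closes the trans epoxide, so that both epoxide stereocentres are set by the catalyst irrespective of the remote carbinol centre, and the stabilised ylide then converts the sensitive α-alkoxy aldehyde into the E enal.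

Step 8
Reactants: 12 (E)-3-[(2R,3R)-3-[(2R)-2-hydroxypropyl]oxiran-2-yl]prop-2-enal
Product: 13 (E)-3-[(2S,3R,5R)-3-hydroxy-5-methyltetrahydrofuran-2-yl]prop-2-enal
Conditions: camphorsulfonic acid (10 mol %), CH2Cl2, 0 °C to rt
Reagents that add atoms: none
Why: Acid-catalysed intramolecular epoxide opening (5-endo cyclisation of a hydroxy vinyl epoxide), in which the secondary hydroxyl attacks the allylic epoxide carbon with inversion, the only alternative being a strained 4-exo closure, so that the trans epoxide is translated into the 2,3-trans relationship, C2 (S) is set by inversion and the 2,5-cis relationship follows from the fixed carbinol centre.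

Step 9
Reactants: 13 (E)-3-[(2S,3R,5R)-3-hydroxy-5-methyltetrahydrofuran-2-yl]prop-2-enal
Product: 14 (2S,3R,5R)-2-[(1E,3E)-4-iodobuta-1,3-dien-1-yl]-5-methyltetrahydrofuran-3-ol
Conditions: CrCl2 (8 equiv), CHI3 (3 equiv), THF/1,4-dioxane, 0 °C to rt
Reagents that add atoms: iodoform, IC(I)I
Why: Takai olefination, in which the geminal dichromium species from iodoform and CrCl2 adds to the aldehyde and anti-elimination should give the (E)-alkenyl iodide, extending the enal to the (E,E)-iododiene while excess CrCl2 accommodates the free hydroxyl.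

Step 10
Reactants: 7 6-chloro-5-ethynyl-7-hydroxy-2,2-dimethyl-4H-1,3-benzodioxin-4-one; 14 (2S,3R,5R)-2-[(1E,3E)-4-iodobuta-1,3-dien-1-yl]-5-methyltetrahydrofuran-3-ol
Product: 15 6-chloro-7-hydroxy-5-[(3E,5E)-6-[(2S,3R,5R)-3-hydroxy-5-methyltetrahydrofuran-2-yl]hexa-3,5-dien-1-yn-1-yl]-2,2-dimethyl-4H-1,3-benzodioxin-4-one
Conditions: Pd(PPh3)2Cl2 (5 mol %), CuI (10 mol %), Et3N (3 equiv), degassed THF, rt
Reagents that add atoms: none
Why: Sonogashira coupling: Pd(PPh3)2Cl2 is reduced in situ to zerovalent palladium, which inserts into the alkenyl carbon–iodine bond of 14 with retention of the E geometry, the copper acetylide formed from 7 (its alkyne hydrogen acidified by the acyl-substituted ring) transmetalates, and reductive elimination forms the sp–sp2 bond that becomes C3–C1′ of the target. The closest known reaction type is the Sonogashira coupling of aryl acetylenes with (E)-alkenyl and dienyl iodides. The step exploits that C3 and C4 of the pyranone ring are at the oxidation level of an alkyne flanked by the C1 carboxyl, so the lactone ring need not exist yet; no ring is closed here, the closure being left to the 6-endo-dig addition of step 11. No stereocentre is created, and the three stereocentres of 14 and both E double bonds should pass through unchanged at room temperature under amine base. The selectivity needed is chemoselectivity, secured by the far faster oxidative addition into the alkenyl iodide than into the hindered aryl chloride of 7 and by the inertness of the free phenol, the secondary alcohol and the acyl acetal to these conditions, while exclusion of oxygen suppresses oxidative alkyne dimerisation.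

Step 11
Reactants: 15 6-chloro-7-hydroxy-5-[(3E,5E)-6-[(2S,3R,5R)-3-hydroxy-5-methyltetrahydrofuran-2-yl]hexa-3,5-dien-1-yn-1-yl]-2,2-dimethyl-4H-1,3-benzodioxin-4-one
Product: 16 5-chloro-6,8-dihydroxy-3-[(1E,3E)-4-[(2S,3R,5R)-3-hydroxy-5-methyltetrahydrofuran-2-yl]buta-1,3-dien-1-yl]-1H-isochromen-1-one
Conditions: Ph3PAuCl (5 mol %), AgOTf (5 mol %), CH2Cl2 containing H2O (2 equiv), rt
Reagents that add atoms: none
Why: Gold-catalysed 6-endo-dig cycloisomerisation known for alkynyl benzodioxinones, in which the cationic monovalent gold complex activates the alkyne, the acetonide carbonyl oxygen attacks the distal, dienyl-stabilised alkyne carbon, the resulting 2-aryloxyprop-2-yl cation is hydrolysed by water to acetone, and protodeauration should deliver the pyranone ring with the C8 hydroxyl freed and all stereocentres and E alkenes untouched.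

Compound list
1 | 5,7-dihydroxy-2,2-dimethyl-4H-1,3-benzodioxin-4-one | CC1(C)OC(=O)c2c(O)cc(O)cc2O1 | starting material
2 | 5-hydroxy-2,2-dimethyl-7-[(triisopropylsilyl)oxy]-4H-1,3-benzodioxin-4-one | CC1(C)OC(=O)c2c(O)cc(O[Si](C(C)C)(C(C)C)C(C)C)cc2O1 | intermediate
3 | 2,2-dimethyl-4-oxo-7-[(triisopropylsilyl)oxy]-4H-1,3-benzodioxin-5-yl trifluoromethanesulfonate | CC1(C)OC(=O)c2c(OS(=O)(=O)C(F)(F)F)cc(O[Si](C(C)C)(C(C)C)C(C)C)cc2O1 | intermediate
4 | trimethylsilylacetylene | C#C[Si](C)(C)C | starting material
5 | 2,2-dimethyl-7-[(triisopropylsilyl)oxy]-5-[(trimethylsilyl)ethynyl]-4H-1,3-benzodioxin-4-one | CC1(C)OC(=O)c2c(C#C[Si](C)(C)C)cc(O[Si](C(C)C)(C(C)C)C(C)C)cc2O1 | intermediate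
6 | 5-ethynyl-7-hydroxy-2,2-dimethyl-4H-1,3-benzodioxin-4-one | CC1(C)OC(=O)c2c(C#C)cc(O)cc2O1 | intermediate
7 | 6-chloro-5-ethynyl-7-hydroxy-2,2-dimethyl-4H-1,3-benzodioxin-4-one | CC1(C)OC(=O)c2c(C#C)c(Cl)c(O)cc2O1 | intermediate
8 | (R)-pent-4-en-2-ol | C[C@@H](O)CC=C | starting material
9 | (E)-but-2-enal | C/C=C/C=O | starting material
10 | (R,E)-5-hydroxyhex-2-enal | C[C@@H](O)C/C=C/C=O | intermediate
11 | (2S,3R)-3-[(2R)-2-hydroxypropyl]oxirane-2-carbaldehyde (formed and used in the flask) | C[C@@H](O)C[C@H]1O[C@@H]1C=O | intermediate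
12 | (E)-3-[(2R,3R)-3-[(2R)-2-hydroxypropyl]oxiran-2-yl]prop-2-enal | C[C@@H](O)C[C@H]1O[C@@H]1/C=C/C=O | intermediate
13 | (E)-3-[(2S,3R,5R)-3-hydroxy-5-methyltetrahydrofuran-2-yl]prop-2-enal | C[C@@H]1C[C@@H](O)[C@H](/C=C/C=O)O1 | intermediate
14 | (2S,3R,5R)-2-[(1E,3E)-4-iodobuta-1,3-dien-1-yl]-5-methyltetrahydrofuran-3-ol | C[C@@H]1C[C@@H](O)[C@H](/C=C/C=C/I)O1 | intermediate
15 | 6-chloro-7-hydroxy-5-[(3E,5E)-6-[(2S,3R,5R)-3-hydroxy-5-methyltetrahydrofuran-2-yl]hexa-3,5-dien-1-yn-1-yl]-2,2-dimethyl-4H-1,3-benzodioxin-4-one | C[C@@H]1C[C@@H](O)[C@H](/C=C/C=C/C#Cc2c(Cl)c(O)cc3OC(C)(C)OC(=O)c23)O1 | intermediate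
16 | 5-chloro-6,8-dihydroxy-3-[(1E,3E)-4-[(2S,3R,5R)-3-hydroxy-5-methyltetrahydrofuran-2-yl]buta-1,3-dien-1-yl]-1H-isochromen-1-one | C[C@@H]1C[C@@H](O)[C@H](/C=C/C=C/c2cc3c(Cl)c(O)cc(O)c3c(=O)o2)O1 | target

Total step count: 11. Longest linear sequence: 7 steps (steps 1 to 5, then 10 and 11); the side chain takes 4 steps (6 to 9) before the coupling.

Steps most likely to fail

Step 8, ring closure of 12. The acceptor-substituted vinyl epoxide may close too slowly, so that intermolecular opening, rearrangement of the epoxide to a carbonyl compound or acetal formation at the aldehyde outrun the 5-endo attack. The fallback sets out from 12: Luche reduction (NaBH4, CeCl3·7H2O, MeOH, −40 °C) should give the epoxy allylic alcohol (2R)-1-[(2R,3R)-3-[(E)-3-hydroxyprop-1-en-1-yl]oxiran-2-yl]propan-2-ol F1, whose donor-type vinyl group activates the allylic epoxide carbon. Camphorsulfonic acid in CH2Cl2 should then close the ring with inversion to (2S,3R,5R)-2-[(E)-3-hydroxyprop-1-en-1-yl]-5-methyltetrahydrofuran-3-ol F2. MnO2 in CH2Cl2 oxidises only the allylic alcohol, which brings the route back at 13.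

Step 5, chlorination of 6. Site selectivity between C6 and C8 of the benzodioxinone may be poor, a second chlorination may follow, or the reagent may add to the alkyne. The fallback sets out from 6: NaOMe in MeOH opens the acetonide to methyl 2-ethynyl-4,6-dihydroxybenzoate F3, a true resorcylate in which the ester-chelated hydroxyl directs SO2Cl2 (Et2O, 0 °C) to its para position as in orsellinates, which should give methyl 3-chloro-2-ethynyl-4,6-dihydroxybenzoate F4. Sonogashira coupling of F4 with 14 under the conditions of step 10 should give methyl 3-chloro-4,6-dihydroxy-2-[(3E,5E)-6-[(2S,3R,5R)-3-hydroxy-5-methyltetrahydrofuran-2-yl]hexa-3,5-dien-1-yn-1-yl]benzoate F5. Gold-catalysed 6-endo-dig closure of this methyl ester (Ph3PAuCl, AgOTf, wet CH2Cl2, loss of methanol) brings the route back at 16.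

Step 7, epoxidation and Wittig reaction in one flask. Facial control or material may be lost through interference of the free hydroxyl, oxidation of the product enal by residual peroxide, or a second homologation. The fallback sets out from 10: reduction with NaBH4 and CeCl3·7H2O in MeOH should give (R,E)-hex-2-ene-1,5-diol F6. Sharpless asymmetric epoxidation (Ti(OiPr)4, (−)-diethyl (2S,3S)-tartrate, t-BuOOH, 4 Å molecular sieves, CH2Cl2, −20 °C), which is reagent-controlled at the allylic alcohol, should give [(2R,3R)-3-[(2R)-2-hydroxypropyl]oxiran-2-yl]methanol F7. Oxidation of the primary alcohol only (TEMPO, PhI(OAc)2, CH2Cl2) brings the route back at 11, which is treated with the ylide as in step 7 to give 12.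

Further compounds
F1 | step 8 | (2R)-1-[(2R,3R)-3-[(E)-3-hydroxyprop-1-en-1-yl]oxiran-2-yl]propan-2-ol | C[C@@H](O)C[C@H]1O[C@@H]1/C=C/CO
F2 | step 8 | (2S,3R,5R)-2-[(E)-3-hydroxyprop-1-en-1-yl]-5-methyltetrahydrofuran-3-ol | C[C@@H]1C[C@@H](O)[C@H](/C=C/CO)O1
F3 | step 5 | methyl 2-ethynyl-4,6-dihydroxybenzoate | COC(=O)c1c(O)cc(O)cc1C#C
F4 | step 5 | methyl 3-chloro-2-ethynyl-4,6-dihydroxybenzoate | COC(=O)c1c(O)cc(O)c(Cl)c1C#C
F5 | step 5 | methyl 3-chloro-4,6-dihydroxy-2-[(3E,5E)-6-[(2S,3R,5R)-3-hydroxy-5-methyltetrahydrofuran-2-yl]hexa-3,5-dien-1-yn-1-yl]benzoate | C[C@@H]1C[C@@H](O)[C@H](/C=C/C=C/C#Cc2c(Cl)c(O)cc(O)c2C(=O)OC)O1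
F6 | step 7 | (R,E)-hex-2-ene-1,5-diol | C[C@@H](O)C/C=C/CO
F7 | step 7 | [(2R,3R)-3-[(2R)-2-hydroxypropyl]oxiran-2-yl]methanol | C[C@@H](O)C[C@H]1O[C@@H]1CO
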